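**Retrosynthetic overview**

1. The last step is peracid epoxidation of the 1(10)-olefin; before it come SN2 chlorination at C3 (from the 3R alcohol) and α-methylenation of the γ-lactone.
2. The γ-lactone, the C6 stereocenter and the C8 ester come from one Evans–Tishchenko coupling of a β-hydroxy ketone with the side-chain aldehyde, itself made from ethyl (S)-3-hydroxybutanoate by two Fráter–Seebach steps.
3. The ten-membered ring is made first, by anionic oxy-Cope rearrangement of a trans-1,2-dialkenylcyclohexenol (C8–C9 formed, C1–C6 cleaved); the enolate is trapped at C7 with tert-butyl bromoacetate.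
4. The cyclohexenol comes from a (Z)-2-alkoxyvinyllithium and a 4-silyloxy-isopiperitenone, made from (R)-carvone by Wharton transposition and allylic oxidation.
5. Ring order: cyclohexene (bought) → ten-membered carbocycle (oxy-Cope) → γ-lactone → oxirane.

Assumption: ten-membered-ring compounds are numbered as germacranes (ring C1–C10, lactone carbons C11–C13, C14 on C10, C15 on C4), and the three starting materials and all reagents are taken as commercial.

**Route**

Step 1
Reactants: 1 (R)-(−)-carvone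
Product: 2 (1R,4R,6R)-1-methyl-4-(prop-1-en-2-yl)-7-oxabicyclo[4.1.0]heptan-2-one
Conditions: 30% H2O2, NaOH (cat.), MeOH, 0 °C
Reagents that add atoms: hydrogen peroxide (OO)
Why: Weitz–Scheffer nucleophilic epoxidation touches only the enone (the isopropenyl olefin is inert), and hydroperoxide attacks axially on the face anti to the isopropenyl group, so the oxirane is trans to it.

Step 2
Reactants: 2 (1R,4R,6R)-1-methyl-4-(prop-1-en-2-yl)-7-oxabicyclo[4.1.0]heptan-2-one
Product: 4 (1R,5S)-2-methyl-5-(prop-1-en-2-yl)cyclohex-2-en-1-ol (trans-carveol), via epoxy hydrazone 3 (not isolated)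
Conditions: N2H4·H2O, AcOH (cat.), MeOH, 0 °C → rt
Reagents that add atoms: none
Why: In the Wharton transposition the epoxy hydrazone fragments with loss of N2, shifting the double bond and leaving the former oxirane C–O bond untouched, so the new carbinol keeps its configuration with OH trans to isopropenyl.

Step 3
Reactants: 4 (1R,5S)-2-methyl-5-(prop-1-en-2-yl)cyclohex-2-en-1-ol (trans-carveol)
Product: 5 triethyl{[(1R,5S)-2-methyl-5-(prop-1-en-2-yl)cyclohex-2-en-1-yl]oxy}silane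
Conditions: Et3SiCl, imidazole, DMF, 0 °C
Reagents that add atoms: chlorotriethylsilane (CC[Si](Cl)(CC)CC)
Why: Imidazole-assisted silylation of a secondary allylic alcohol touches no stereocenter and gives an ether that survives the oxidant, organolithium and amide bases used later.

Step 4
Reactants: 5 triethyl{[(1R,5S)-2-methyl-5-(prop-1-en-2-yl)cyclohex-2-en-1-yl]oxy}silane
Product: 7 (4R,6S)-3-methyl-6-(prop-1-en-2-yl)-4-[(triethylsilyl)oxy]cyclohex-2-en-1-one, via allylic tert-butyl peroxide 6 (not isolated)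
Conditions: Rh2(cap)4 (dirhodium tetracaprolactamate, 1 mol%), t-BuOOH (70% aq., 5 equiv), ClCH2CH2Cl, 40 °C
Reagents that add atoms: tert-butyl hydroperoxide (CC(C)(C)OO)
Why: In this dirhodium-catalysed radical allylic C–H oxidation the peroxyl radical abstracts the axial allylic hydrogen of the ring CH2 (the silyloxy methine C–H is pseudo-equatorial and shielded), the mixed peroxide collapses to the enone, and the base-free medium leaves the α-isopropenyl stereocenter unepimerised.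

Step 5
Reactants: 8 4-methoxybenzyl alcohol
Product: 9 1-[(ethenyloxy)methyl]-4-methoxybenzene (4-methoxybenzyl vinyl ether)
Conditions: Hg(OAc)2 (5 mol%), ethyl vinyl ether (solvent), reflux
Reagents that add atoms: ethyl vinyl ether (C=COCC)
Why: Mercury-catalysed transetherification (transvinylation) of a primary alcohol is driven by the large excess of ethyl vinyl ether and involves no stereocenter.

Step 6
Reactants: 9 1-[(ethenyloxy)methyl]-4-methoxybenzene (4-methoxybenzyl vinyl ether)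
Product: 11 1-{[(Z)-2-bromoethenyl]oxymethyl}-4-methoxybenzene, via dibromo ether 10 (not isolated)
Conditions: Br2 (1.0 equiv), CH2Cl2, −78 °C; then Et3N, −78 °C → reflux
Reagents that add atoms: bromine (BrBr)
Why: Bromine addition to the electron-rich vinyl ether followed by amine-induced dehydrobromination of the α-bromo ether gives the (Z)-β-bromovinyl ether, as known for the ethyl analogue.

Step 7
Reactants: 11 1-{[(Z)-2-bromoethenyl]oxymethyl}-4-methoxybenzene; 7 (4R,6S)-3-methyl-6-(prop-1-en-2-yl)-4-[(triethylsilyl)oxy]cyclohex-2-en-1-one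
Product: 13 (1S,4R,6S)-1-{(Z)-2-[(4-methoxybenzyl)oxy]ethenyl}-3-methyl-6-(prop-1-en-2-yl)-4-[(triethylsilyl)oxy]cyclohex-2-en-1-ol, via alkoxyvinyllithium 12 (not isolated)
Conditions: 11 (1.5 equiv), t-BuLi (3.0 equiv), Et2O, −78 °C; then 7, THF, −78 °C; then H2O
Reagents that add atoms: none
Why: Bromine–lithium exchange with retention gives the oxygen-chelated, configurationally stable (Z)-vinyllithium, which adds 1,2 to the enone carbonyl anti to the adjacent equatorial isopropenyl group (steric approach control), so the two alkenyl groups end up trans-diequatorial and the hydroxyl cis to isopropenyl.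

Step 8
Reactants: 13 (1S,4R,6S)-1-{(Z)-2-[(4-methoxybenzyl)oxy]ethenyl}-3-methyl-6-(prop-1-en-2-yl)-4-[(triethylsilyl)oxy]cyclohex-2-en-1-ol
Product: 16 tert-butyl 2-[(1R,2R,4E,7R,8Z)-2-[(4-methoxybenzyl)oxy]-4,8-dimethyl-10-oxo-7-[(triethylsilyl)oxy]cyclodeca-4,8-dien-1-yl]acetate, via potassium alkoxide 14 (not isolated), via potassium enolate 15 (not isolated)
Conditions: KN(SiMe3)2 (1.1 equiv), 18-crown-6, THF, −78 → 0 °C; then BrCH2CO2t-Bu, −78 °C
Reagents that add atoms: tert-butyl bromoacetate (CC(C)(C)OC(=O)CBr)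
Why: In the anionic oxy-Cope rearrangement the alkoxide undergoes the [3,3] shift through a chair transition state with both cyclohexene ring bonds equatorial and the (Z)-alkoxy group axial, which forms C8–C9, makes the 1(10)-olefin E, keeps the ring olefin as the 4Z-olefin and transfers the chirality of C1 to C8 (8R), and the resulting enolate is then alkylated at C7 on its outer face, anti to the C8–C9 ring bond with the C8 alkoxy group inside (2,3-anti, 7R).

Step 9
Reactants: 16 tert-butyl 2-[(1R,2R,4E,7R,8Z)-2-[(4-methoxybenzyl)oxy]-4,8-dimethyl-10-oxo-7-[(triethylsilyl)oxy]cyclodeca-4,8-dien-1-yl]acetate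
Product: 17 tert-butyl 2-[(1R,2R,4E,7R,8Z)-2-hydroxy-4,8-dimethyl-10-oxo-7-[(triethylsilyl)oxy]cyclodeca-4,8-dien-1-yl]acetate
Conditions: DDQ (1.2 equiv), CH2Cl2/pH 7 buffer, 0 °C
Reagents that add atoms: none
Why: Oxidative cleavage of the 4-methoxybenzyl ether by DDQ (benzylic hydride abstraction, then hydrolysis) runs under buffered neutral conditions that spare the silyl ether, do not dehydrate the β-hydroxy ketone and cannot lactonise the tert-butyl ester, and no stereocenter changes.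

Step 10
Reactants: 18 ethyl (S)-3-hydroxybutanoate
Product: 20 ethyl (2S,3S)-3-hydroxy-2-methylbutanoate, via dilithium alkoxide-enolate 19 (not isolated)
Conditions: LiN(i-Pr)2 (2.2 equiv), THF, −50 → −15 °C; then MeI, DMPU, −78 → 0 °C; then H2O
Reagents that add atoms: iodomethane (CI)
Why: In the Fráter–Seebach alkylation the lithium-chelated dianion is methylated on the face anti to the C3 methyl group of the six-membered chelate, giving the 2,3-anti (2S,3S) ester under control of the purchased stereocenter.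

Step 11
Reactants: 20 ethyl (2S,3S)-3-hydroxy-2-methylbutanoate
Product: 22 ethyl (2S,3S)-2,3-dihydroxy-2-methylbutanoate, via dilithium dianion 21 (not isolated)
Conditions: LiN(i-Pr)2 (2.3 equiv), THF, −78 → −20 °C; then MoO5·pyridine·HMPA (MoOPH), −78 → −40 °C; then H2O
Reagents that add atoms: MoO5·pyridine·HMPA (O=[Mo]12(OO1)OO2.c1ccncc1.CN(C)P(=O)(N(C)C)N(C)C)
Why: This second Fráter–Seebach-type step uses Vedejs enolate hydroxylation, and the chelated tetrasubstituted dianion takes up oxygen on the same face (anti to the C3 methyl), so OH occupies the position the methyl entered in step 10 and the quaternary center is 2S.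

Step 12
Reactants: 22 ethyl (2S,3S)-2,3-dihydroxy-2-methylbutanoate
Product: 24 ethyl (2S,3S)-3-[(tert-butyldimethylsilyl)oxy]-2-methyl-2-[(triethylsilyl)oxy]butanoate, via mono-TBS ether 23 (not isolated)
Conditions: t-BuMe2SiOTf (1.05 equiv), 2,6-lutidine, CH2Cl2, −78 °C; then Et3SiOTf (1.5 equiv), −78 → 0 °C
Reagents that add atoms: tert-butyldimethylsilyl triflate (CC(C)(C)[Si](C)(C)OS(=O)(=O)C(F)(F)F); triethylsilyl triflate (CC[Si](CC)(CC)OS(=O)(=O)C(F)(F)F)
Why: In this silyl triflate silylation only the secondary hydroxyl reacts with the bulky TBS triflate at −78 °C, after which the smaller TES triflate caps the tertiary hydroxyl, and no stereocenter is touched.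

Step 13
Reactants: 24 ethyl (2S,3S)-3-[(tert-butyldimethylsilyl)oxy]-2-methyl-2-[(triethylsilyl)oxy]butanoate
Product: 25 (2S,3S)-3-[(tert-butyldimethylsilyl)oxy]-2-methyl-2-[(triethylsilyl)oxy]butanal
Conditions: i-Bu2AlH (1.1 equiv), CH2Cl2, −78 °C; then H2O
Reagents that add atoms: none
Why: In this partial ester reduction the aluminium hemiacetal of the hindered α-silyloxy ester is stable at −78 °C and releases the aldehyde only on work-up, and the quaternary α-carbon cannot epimerise.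

Step 14
Reactants: 17 tert-butyl 2-[(1R,2R,4E,7R,8Z)-2-hydroxy-4,8-dimethyl-10-oxo-7-[(triethylsilyl)oxy]cyclodeca-4,8-dien-1-yl]acetate; 25 (2S,3S)-3-[(tert-butyldimethylsilyl)oxy]-2-methyl-2-[(triethylsilyl)oxy]butanal
Product: 27 tert-butyl 2-[(1S,2R,4E,7R,8Z,10R)-10-hydroxy-4,8-dimethyl-2-{[(2S,3S)-3-[(tert-butyldimethylsilyl)oxy]-2-methyl-2-[(triethylsilyl)oxy]butanoyl]oxy}-7-[(triethylsilyl)oxy]cyclodeca-4,8-dien-1-yl]acetate, via hemiacetal 26 (not isolated)
Conditions: SmI2 (0.3 equiv), 25 (3 equiv), THF, −10 °C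
Reagents that add atoms: none
Why: In the Evans–Tishchenko reduction the C8 hydroxyl adds to the aldehyde and the samarium-bound hemiacetal delivers its hydride intramolecularly through a chair six-membered transition state to the C6 ketone, which sets C6 1,3-anti to C8 (6R), turns the aldehyde carbon into the C8 ester and leaves O6 as the only free hydroxyl.

Step 15
Reactants: 27 tert-butyl 2-[(1S,2R,4E,7R,8Z,10R)-10-hydroxy-4,8-dimethyl-2-{[(2S,3S)-3-[(tert-butyldimethylsilyl)oxy]-2-methyl-2-[(triethylsilyl)oxy]butanoyl]oxy}-7-[(triethylsilyl)oxy]cyclodeca-4,8-dien-1-yl]acetate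
Product: 31 (1(10)E,4Z,3R,6R,7R,8R)-8-{[(2S,3S)-3-[(tert-butyldimethylsilyl)oxy]-2-methyl-2-[(triethylsilyl)oxy]butanoyl]oxy}-3-[(triethylsilyl)oxy]germacra-1(10),4,11(13)-trien-12,6-olide, via lactone 28 (not isolated), via Mannich base 29 (not isolated), via trimethylammonium iodide 30 (not isolated)
Conditions: LiN(SiMe3)2 (1.1 equiv), THF, −78 → 0 °C; LiN(i-Pr)2 (1.5 equiv), −78 °C; CH2=NMe2+ I−, −78 °C → rt; then MeI, MeOH, rt; then aq. NaHCO3, CH2Cl2
Reagents that add atoms: N,N-dimethylmethyleneiminium iodide (C=[N+](C)C.[I-])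
Why: The O6 lithium alkoxide closes the trans-fused γ-lactone by 5-exo attack on the tert-butyl ester (O8 is already acylated, so the regiochemistry is unambiguous), and α-methylenation follows by Mannich reaction of the lactone enolate with Eschenmoser's salt, N-methylation and base-induced elimination of trimethylamine, the O8 acyl group having no α-hydrogen and C11 ending sp2.

Step 16
Reactants: 31 (1(10)E,4Z,3R,6R,7R,8R)-8-{[(2S,3S)-3-[(tert-butyldimethylsilyl)oxy]-2-methyl-2-[(triethylsilyl)oxy]butanoyl]oxy}-3-[(triethylsilyl)oxy]germacra-1(10),4,11(13)-trien-12,6-olide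
Product: 32 (1(10)E,4Z,3R,6R,7R,8R)-8-{[(2S,3S)-3-[(tert-butyldimethylsilyl)oxy]-2-methyl-2-[(triethylsilyl)oxy]butanoyl]oxy}-3-hydroxygermacra-1(10),4,11(13)-trien-12,6-olide
Conditions: HF·pyridine, excess pyridine, THF, 0 °C
Reagents that add atoms: none
Why: Under buffered fluoride desilylation the unhindered secondary allylic TES ether at C3 is cleaved much faster than the neopentyl-type secondary TBS ether and the tertiary TES ether of the side chain.

Step 17
Reactants: 32 (1(10)E,4Z,3R,6R,7R,8R)-8-{[(2S,3S)-3-[(tert-butyldimethylsilyl)oxy]-2-methyl-2-[(triethylsilyl)oxy]butanoyl]oxy}-3-hydroxygermacra-1(10),4,11(13)-trien-12,6-olide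
Product: 34 (1(10)E,4Z,3S,6R,7R,8R)-8-{[(2S,3S)-3-[(tert-butyldimethylsilyl)oxy]-2-methyl-2-[(triethylsilyl)oxy]butanoyl]oxy}-3-chlorogermacra-1(10),4,11(13)-trien-12,6-olide, via alkoxyphosphonium chloride 33 (not isolated)
Conditions: Cl3CCOCCl3, CH2Cl2, −20 °C; PPh3 added last, −20 → 0 °C
Reagents that add atoms: hexachloroacetone (ClC(Cl)(Cl)C(=O)C(Cl)(Cl)Cl)
Why: In this Appel-type chlorination with the Magid reagent, chloride displaces the alkoxyphosphonium group by SN2 with inversion (3R alcohol to 3S chloride) at low temperature, conditions known to avoid allylic transposition, while the side-chain hydroxyls are still silylated.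

Step 18
Reactants: 34 (1(10)E,4Z,3S,6R,7R,8R)-8-{[(2S,3S)-3-[(tert-butyldimethylsilyl)oxy]-2-methyl-2-[(triethylsilyl)oxy]butanoyl]oxy}-3-chlorogermacra-1(10),4,11(13)-trien-12,6-olide
Product: 35 (1(10)E,4Z,3S,6R,7R,8R)-3-chloro-8-{[(2S,3S)-2,3-dihydroxy-2-methylbutanoyl]oxy}germacra-1(10),4,11(13)-trien-12,6-olide
Conditions: HF·pyridine, THF, 0 °C → rt
Reagents that add atoms: none
Why: Global fluoride desilylation removes the remaining secondary TBS and tertiary TES ethers without base or aqueous acid, so the allylic chloride, the ester, the diene and the α-methylene lactone survive.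

Step 19
Reactants: 35 (1(10)E,4Z,3S,6R,7R,8R)-3-chloro-8-{[(2S,3S)-2,3-dihydroxy-2-methylbutanoyl]oxy}germacra-1(10),4,11(13)-trien-12,6-olide
Product: 36 (1R,3S,6R,7R,8R,10R,4Z)-3-chloro-1,10-epoxy-8-{[(2S,3S)-2,3-dihydroxy-2-methylbutanoyl]oxy}germacra-4,11(13)-dien-12,6-olide (CNP0325326.6)
Conditions: mCPBA (1.05 equiv), NaHCO3, CH2Cl2, 0 °C
Reagents that add atoms: 3-chloroperbenzoic acid (OOC(=O)c1cccc(Cl)c1)
Why: In this Prilezhaev epoxidation the strained, electron-rich E-1(10)-olefin reacts far faster than the 4,5-olefin (deactivated by the allylic chlorine and lactone oxygen) and the electron-poor methylene lactone, and the peracid adds stereospecifically (E-olefin to trans-oxirane) to the outer face of the olefin in the crossed ring conformation, which is expected to give the (1R,10R) epoxide.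

**Compound list**

1 | (R)-(−)-carvone, (5R)-2-methyl-5-(prop-1-en-2-yl)cyclohex-2-en-1-one | CC1=CC[C@H](CC1=O)C(C)=C | starting material
2 | (1R,4R,6R)-1-methyl-4-(prop-1-en-2-yl)-7-oxabicyclo[4.1.0]heptan-2-one (oxirane trans to isopropenyl) | C[C@@]12O[C@@H]1C[C@H](CC2=O)C(C)=C | intermediate
3 | hydrazone of epoxy ketone 2 (C=N–NH2 in place of C=O, stereocenters unchanged) | C[C@@]12O[C@@H]1C[C@H](CC2=NN)C(C)=C | intermediate
4 | (1R,5S)-2-methyl-5-(prop-1-en-2-yl)cyclohex-2-en-1-ol (trans-carveol) | CC1=CC[C@@H](C[C@H]1O)C(C)=C | intermediate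
5 | triethyl{[(1R,5S)-2-methyl-5-(prop-1-en-2-yl)cyclohex-2-en-1-yl]oxy}silane | CC1=CC[C@@H](C[C@H]1O[Si](CC)(CC)CC)C(C)=C | intermediate
6 | allylic tert-butyl peroxide of 5 (t-BuOO on the ring CH2 next to the olefinic CH, epimer mixture) | CC1=CC(OOC(C)(C)C)[C@@H](C[C@H]1O[Si](CC)(CC)CC)C(C)=C | intermediate
7 | (4R,6S)-3-methyl-6-(prop-1-en-2-yl)-4-[(triethylsilyl)oxy]cyclohex-2-en-1-one | CC1=CC(=O)[C@@H](C[C@H]1O[Si](CC)(CC)CC)C(C)=C | intermediate
8 | 4-methoxybenzyl alcohol | COc1ccc(CO)cc1 | starting material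
9 | 1-[(ethenyloxy)methyl]-4-methoxybenzene (4-methoxybenzyl vinyl ether) | COc1ccc(COC=C)cc1 | intermediate
10 | 1-[(1,2-dibromoethoxy)methyl]-4-methoxybenzene | COc1ccc(COC(Br)CBr)cc1 | intermediate
11 | 1-{[(Z)-2-bromoethenyl]oxymethyl}-4-methoxybenzene | COc1ccc(CO/C=C\Br)cc1 | intermediate
12 | (Z)-2-[(4-methoxybenzyl)oxy]ethenyllithium | COc1ccc(CO/C=C\[Li])cc1 | intermediate
13 | (1S,4R,6S)-1-{(Z)-2-[(4-methoxybenzyl)oxy]ethenyl}-3-methyl-6-(prop-1-en-2-yl)-4-[(triethylsilyl)oxy]cyclohex-2-en-1-ol (OH cis to isopropenyl) | CC1=C[C@@](O)(/C=C\OCc2ccc(OC)cc2)[C@@H](C[C@H]1O[Si](CC)(CC)CC)C(C)=C | intermediate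
14 | potassium alkoxide of 13 | CC1=C[C@@]([O-])(/C=C\OCc2ccc(OC)cc2)[C@@H](C[C@H]1O[Si](CC)(CC)CC)C(C)=C.[K+] | intermediate
15 | potassium C6(O)=C7 enolate of the (1(10)E,4Z)-cyclodecadienone, 3R-OTES, 8R-OPMB | [C@@H]1(OCc2ccc(OC)cc2)C/C(C)=C/C[C@@H](O[Si](CC)(CC)CC)/C(C)=C\C([O-])=C\1.[K+] | intermediate
16 | tert-butyl 2-[(1R,2R,4E,7R,8Z)-2-[(4-methoxybenzyl)oxy]-4,8-dimethyl-10-oxo-7-[(triethylsilyl)oxy]cyclodeca-4,8-dien-1-yl]acetate (germacrane 3R,7R,8R) | CC(C)(C)OC(=O)C[C@H]1C(=O)/C=C(/C)[C@H](O[Si](CC)(CC)CC)C/C=C(\C)C[C@H]1OCc1ccc(OC)cc1 | intermediate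
17 | tert-butyl 2-[(1R,2R,4E,7R,8Z)-2-hydroxy-4,8-dimethyl-10-oxo-7-[(triethylsilyl)oxy]cyclodeca-4,8-dien-1-yl]acetate | CC(C)(C)OC(=O)C[C@H]1C(=O)/C=C(/C)[C@H](O[Si](CC)(CC)CC)C/C=C(\C)C[C@H]1O | intermediate
18 | ethyl (S)-3-hydroxybutanoate | CCOC(=O)C[C@H](C)O | starting material
19 | dilithium alkoxide-enolate of 18 | CCOC([O-])=C[C@H](C)[O-].[Li+].[Li+] | intermediate
20 | ethyl (2S,3S)-3-hydroxy-2-methylbutanoate | CCOC(=O)[C@@H](C)[C@H](C)O | intermediate
21 | dilithium alkoxide-enolate of 20 | CCOC([O-])=C(C)[C@H](C)[O-].[Li+].[Li+] | intermediate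
22 | ethyl (2S,3S)-2,3-dihydroxy-2-methylbutanoate | CCOC(=O)[C@@](C)(O)[C@H](C)O | intermediate
23 | ethyl (2S,3S)-3-[(tert-butyldimethylsilyl)oxy]-2-hydroxy-2-methylbutanoate | CCOC(=O)[C@@](C)(O)[C@H](C)O[Si](C)(C)C(C)(C)C | intermediate
24 | ethyl (2S,3S)-3-[(tert-butyldimethylsilyl)oxy]-2-methyl-2-[(triethylsilyl)oxy]butanoate | CCOC(=O)[C@@](C)(O[Si](CC)(CC)CC)[C@H](C)O[Si](C)(C)C(C)(C)C | intermediate
25 | (2S,3S)-3-[(tert-butyldimethylsilyl)oxy]-2-methyl-2-[(triethylsilyl)oxy]butanal | O=C[C@@](C)(O[Si](CC)(CC)CC)[C@H](C)O[Si](C)(C)C(C)(C)C | intermediate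
26 | hemiacetal of 17 (O8) with aldehyde 25 (samarium-bound in the flask, hemiacetal carbon unassigned) | CC(C)(C)OC(=O)C[C@H]1C(=O)/C=C(/C)[C@H](O[Si](CC)(CC)CC)C/C=C(\C)C[C@H]1OC(O)[C@@](C)(O[Si](CC)(CC)CC)[C@H](C)O[Si](C)(C)C(C)(C)C | intermediate
27 | tert-butyl 2-[(1S,2R,4E,7R,8Z,10R)-10-hydroxy-4,8-dimethyl-2-{[(2S,3S)-3-[(tert-butyldimethylsilyl)oxy]-2-methyl-2-[(triethylsilyl)oxy]butanoyl]oxy}-7-[(triethylsilyl)oxy]cyclodeca-4,8-dien-1-yl]acetate (germacrane 3R,6R,7S,8R) | CC(C)(C)OC(=O)C[C@H]1[C@H](O)/C=C(/C)[C@H](O[Si](CC)(CC)CC)C/C=C(\C)C[C@H]1OC(=O)[C@@](C)(O[Si](CC)(CC)CC)[C@H](C)O[Si](C)(C)C(C)(C)C | intermediate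
28 | (1(10)E,4Z,3R,6R,7R,8R)-8-{[(2S,3S)-3-[(tert-butyldimethylsilyl)oxy]-2-methyl-2-[(triethylsilyl)oxy]butanoyl]oxy}-3-[(triethylsilyl)oxy]-13-norgermacra-1(10),4-dien-12,6-olide | C1C(=O)O[C@@H]2/C=C(/C)[C@H](O[Si](CC)(CC)CC)C/C=C(\C)C[C@@H](OC(=O)[C@@](C)(O[Si](CC)(CC)CC)[C@H](C)O[Si](C)(C)C(C)(C)C)[C@@H]12 | intermediate
29 | 11-[(dimethylamino)methyl] derivative of lactone 28 (C11 epimers) | CN(C)CC1C(=O)O[C@@H]2/C=C(/C)[C@H](O[Si](CC)(CC)CC)C/C=C(\C)C[C@@H](OC(=O)[C@@](C)(O[Si](CC)(CC)CC)[C@H](C)O[Si](C)(C)C(C)(C)C)[C@@H]12 | intermediate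
30 | 11-[(trimethylammonio)methyl] iodide derived from 29 | C[N+](C)(C)CC1C(=O)O[C@@H]2/C=C(/C)[C@H](O[Si](CC)(CC)CC)C/C=C(\C)C[C@@H](OC(=O)[C@@](C)(O[Si](CC)(CC)CC)[C@H](C)O[Si](C)(C)C(C)(C)C)[C@@H]12.[I-] | intermediate
31 | (1(10)E,4Z,3R,6R,7R,8R)-8-{[(2S,3S)-3-[(tert-butyldimethylsilyl)oxy]-2-methyl-2-[(triethylsilyl)oxy]butanoyl]oxy}-3-[(triethylsilyl)oxy]germacra-1(10),4,11(13)-trien-12,6-olide | C=C1C(=O)O[C@@H]2/C=C(/C)[C@H](O[Si](CC)(CC)CC)C/C=C(\C)C[C@@H](OC(=O)[C@@](C)(O[Si](CC)(CC)CC)[C@H](C)O[Si](C)(C)C(C)(C)C)[C@@H]12 | intermediate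
32 | (1(10)E,4Z,3R,6R,7R,8R)-8-{[(2S,3S)-3-[(tert-butyldimethylsilyl)oxy]-2-methyl-2-[(triethylsilyl)oxy]butanoyl]oxy}-3-hydroxygermacra-1(10),4,11(13)-trien-12,6-olide | C=C1C(=O)O[C@@H]2/C=C(/C)[C@H](O)C/C=C(\C)C[C@@H](OC(=O)[C@@](C)(O[Si](CC)(CC)CC)[C@H](C)O[Si](C)(C)C(C)(C)C)[C@@H]12 | intermediate
33 | 3-O-triphenylphosphonium chloride of 32 | C=C1C(=O)O[C@@H]2/C=C(/C)[C@H](O[P+](c3ccccc3)(c3ccccc3)c3ccccc3)C/C=C(\C)C[C@@H](OC(=O)[C@@](C)(O[Si](CC)(CC)CC)[C@H](C)O[Si](C)(C)C(C)(C)C)[C@@H]12.[Cl-] | intermediate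
34 | (1(10)E,4Z,3S,6R,7R,8R)-8-{[(2S,3S)-3-[(tert-butyldimethylsilyl)oxy]-2-methyl-2-[(triethylsilyl)oxy]butanoyl]oxy}-3-chlorogermacra-1(10),4,11(13)-trien-12,6-olide | C=C1C(=O)O[C@@H]2/C=C(/C)[C@@H](Cl)C/C=C(\C)C[C@@H](OC(=O)[C@@](C)(O[Si](CC)(CC)CC)[C@H](C)O[Si](C)(C)C(C)(C)C)[C@@H]12 | intermediate
35 | (1(10)E,4Z,3S,6R,7R,8R)-3-chloro-8-{[(2S,3S)-2,3-dihydroxy-2-methylbutanoyl]oxy}germacra-1(10),4,11(13)-trien-12,6-olide | C=C1C(=O)O[C@@H]2/C=C(/C)[C@@H](Cl)C/C=C(\C)C[C@@H](OC(=O)[C@@](C)(O)[C@H](C)O)[C@@H]12 | intermediate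
36 | (1R,3S,6R,7R,8R,10R,4Z)-3-chloro-1,10-epoxy-8-{[(2S,3S)-2,3-dihydroxy-2-methylbutanoyl]oxy}germacra-4,11(13)-dien-12,6-olide (CNP0325326.6) | C=C1C(=O)O[C@@H]2/C=C(/C)[C@@H](Cl)C[C@H]3O[C@]3(C)C[C@@H](OC(=O)[C@@](C)(O)[C@H](C)O)[C@@H]12 | target

**Step count and risks**

Total steps: 19. Longest linear sequence: 13 steps (steps 1–4, 7–9 and 14–19, from carvone).

Most likely to fail, 1 – step 8 (oxy-Cope and enolate alkylation). The potassium enolate carries a β-alkoxy group and may lose 4-methoxybenzyl oxide (E1cB) or alkylate with poor face selectivity at C7. The fallback sets out from 13 and avoids a free potassium enolate at 0 °C. Compound 13 is silylated (Me3SiCl, imidazole, DMF) to the trimethylsilyl ether F1. F1 undergoes the neutral siloxy-Cope rearrangement on heating (PhMe, sealed silylated tube, about 200 °C) through the same chair to the ten-membered trimethylsilyl enol ether F2. MeLi (THF, −20 °C) then liberates the lithium enolate regiospecifically, and alkylation with tert-butyl bromoacetate (DMPU, −78 °C) comes back to the route at 16.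

Most likely to fail, 2 – step 14 (Evans–Tishchenko coupling). The α-quaternary aldehyde 25 is hindered and SmI2 may touch the enone. The fallback sets out from 17 and separates reduction from acylation. Compound 17 is reduced by the Evans–Tishchenko reaction with acetaldehyde (SmI2 cat., THF, −10 °C) to the 8-acetate 6-alcohol F3. LiN(SiMe3)2 closes the lactone to the acetoxy lactone F4, and K2CO3 in MeOH at 0 °C removes the acetate to give the 8-hydroxy lactone F5. Separately, aldehyde 25 is oxidised (NaClO2, NaH2PO4, 2-methyl-2-butene, t-BuOH/H2O) to the silylated acid F6. Yamaguchi esterification of F5 with F6 (2,4,6-trichlorobenzoyl chloride, Et3N, DMAP, PhMe) comes back to the route at 28, from which the methylenation half of step 15 continues.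

Most likely to fail, 3 – step 19 (face selectivity of the epoxidation). The outer face of the 1(10)-olefin in the reacting conformer may be the wrong one. The fallback sets out from 35 and delivers oxygen to the opposite face. N-Bromosuccinimide in aqueous THF at 0 °C forms the bromonium ion on the face the peracid prefers, and water opens it anti at the tertiary C10 to give the bromohydrin F7. K2CO3 in acetone then closes the oxirane with inversion at C1, which comes back to the route at 36.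

**Further compounds**

F1 | step 8 | trimethylsilyl ether of carbinol 13 | CC1=C[C@@](O[Si](C)(C)C)(/C=C\OCc2ccc(OC)cc2)[C@@H](C[C@H]1O[Si](CC)(CC)CC)C(C)=C
F2 | step 8 | ten-membered C6(OSiMe3)=C7 trimethylsilyl enol ether (1(10)E,4Z; 3R-OTES, 8R-OPMB) | [C@@H]1(OCc2ccc(OC)cc2)C/C(C)=C/C[C@@H](O[Si](CC)(CC)CC)/C(C)=C\C(O[Si](C)(C)C)=C\1
F3 | step 14 | tert-butyl 2-[(1S,2R,4E,7R,8Z,10R)-2-acetoxy-10-hydroxy-4,8-dimethyl-7-[(triethylsilyl)oxy]cyclodeca-4,8-dien-1-yl]acetate | CC(C)(C)OC(=O)C[C@H]1[C@H](O)/C=C(/C)[C@H](O[Si](CC)(CC)CC)C/C=C(\C)C[C@H]1OC(C)=O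
F4 | step 14 | (1(10)E,4Z,3R,6R,7R,8R)-8-acetoxy-3-[(triethylsilyl)oxy]-13-norgermacra-1(10),4-dien-12,6-olide | C1C(=O)O[C@@H]2/C=C(/C)[C@H](O[Si](CC)(CC)CC)C/C=C(\C)C[C@@H](OC(C)=O)[C@@H]12
F5 | step 14 | (1(10)E,4Z,3R,6R,7R,8R)-8-hydroxy-3-[(triethylsilyl)oxy]-13-norgermacra-1(10),4-dien-12,6-olide | C1C(=O)O[C@@H]2/C=C(/C)[C@H](O[Si](CC)(CC)CC)C/C=C(\C)C[C@@H](O)[C@@H]12
F6 | step 14 | (2S,3S)-3-[(tert-butyldimethylsilyl)oxy]-2-methyl-2-[(triethylsilyl)oxy]butanoic acid | OC(=O)[C@@](C)(O[Si](CC)(CC)CC)[C@H](C)O[Si](C)(C)C(C)(C)C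
F7 | step 19 | 1-bromo-10-hydroxy bromohydrin of 35 (Br at C1, OH at C10, anti addition, set for closure to the 1R,10R oxirane) | C=C1C(=O)O[C@@H]2/C=C(/C)[C@@H](Cl)C[C@H](Br)[C@](C)(O)C[C@@H](OC(=O)[C@@](C)(O)[C@H](C)O)[C@@H]12
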